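Target is the reading to watch: in the autumn run it stands at 0.2 % at 4.00 min and at 2.6 % at 10.0 min, while substrate falls to 97.4 %. The two sum to the charge, so I treat target and lost substrate as one count.

- autumn: substrate 0.020 M; reagent in the second phase 0.024 M; the very flask that is asked about, followed so far
- flask: substrate 0.020 M; reagent in the second phase 0.0240 M; time 1.0 h; volume of the second phase over the first 1.0

autumn run (percent of the substrate charged)

| time / min | substrate / % | target / % |
|---|---|---|
| 0.667 | 99.9 | 0 |
| 2.00 | 100.1 | 0.4 |
| 4.00 | 99.4 | 0.2 |
| 6.00 | 98.8 | 1.0 |
| 8.00 | 98.1 | 2.1 |
| 10.0 | 97.4 | 2.6 |

(scatter of a reading: 0.3 percentage points)

- why nothing more happens at 1.0 h, or that something still does (all of the substrate has reacted / it is still moving / forward and back rates have come level)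
- how much of the substrate has reacted by 1.0 h
- how much target there is at 1.0 h, in percent of the substrate charged

- in the second phase: reagent in the second phase; everything else is in the first
- charges count per volume of the first phase; a concentration in a rate is the amount of a species over the volume of its own phase; every rate counts per litre of the first phase
- the analysis behind the earlier runs scatters by 0.3 percentage points, standard deviation
- reactions considered so far: reagent in the reaction phase <-> reagent in the second phase; substrate + reagent in the reaction phase -> target; reagent in the reaction phase <-> dormant form
- the earlier runs hold the two phases in the same ratio of volumes as the flask asked about
- the reaction counts as stopped when no species that holds the substrate changes by six tenths of a point or more over the second half of the time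

After the lag, substrate drops 2 percentage points in 6.00 min. That gives a fractional loss of 0.00339 /min, a pseudo-first-order constant. The drop itself carries about 0.42 points of scatter. By 1.0 h I reckon 0.190 turns, a turn count being that fractional loss multiplied by the time past the lag.

I turn the settings by hand. Time enters the count directly: at 0.500 h I get 8.98 % reacted, and at 1.0 h I get 17.8 %. That leaves 8.8 points for the second half, so the flask is still moving. For the reagent charge, I take k in step with c(reagent in the reaction phase), hence with c(reagent in the second phase). My target uses 14.8 % of that charge, so I hold k constant. I read k at 0.020 M of substrate, and substrate uses up reagent in the reaction phase, so k can shift with that charge.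

The forecast says it is still moving, with 19 % reacted and 19 % target, above my figure, and it notes that "depletion slows this only slightly".

The flask gives it is still moving, with 17.6 % reacted and 17.6 % target.

    reagent in the reaction phase ⇌ reagent in the second phase, rate k1*([reagent in the reaction phase] - [reagent in the second phase]/K1) per volume of the first phase (partition coefficient = 19.0, kL = 0.00540 /s)
    substrate + reagent in the reaction phase → target (k = 0.0650 /M/s)
    reagent in the reaction phase ⇌ dormant form (K = 0.990, k = 0.00100 /s)

Its largest change over the second half is 8.6 points. Its substrate left counts 0.194 turns against my 0.190. A neighbour flask charged with 0.0080 M of substrate has the same charge of reagent in the second phase, and I set my count of 0.190 beside it. It keeps 80 % of its substrate, which is 0.223 turns, and reaches 20.0 %.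

The runs are calculated from invented constants; noise was put on by code.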